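**Plan**

1. Numbering (clerodane): ring A = C1–C5 and C10 (C3=C4); ring B = C5–C10; ring C = C1, C10, C9, C11, C12(=O), C13, C16, with furan C13–C16; lactone = C4, C18(=O), O, C19, C5; C17 = exocyclic CH2; C20 = CH3. Retrosynthesis: after late adjustment of the C7 ester, the C3=C4 bond and C1–H, ring A is cut together with ring B across C5–C10 and C3–C4 (retro-[4+2]) to triene 24.
2. Triene 24 is cut at C1=C10 (enyne ring-closing metathesis), C4=C5 (intramolecular Horner–Wadsworth–Emmons), C7–C8 (Ni/Cr alkenyl–aldehyde coupling) and C9–C11 (ketal Claisen) to methyl (R)-lactate 1, 2,3-dibromofuran 8 and acetonide alcohol 16.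
3. Forward: quaternary C9, then the C7 carbinol, the butenolide and the seven-membered ring C; rings B and A then form together in one intramolecular Diels–Alder step, after which no ring is closed. The end game is C1=C2 reduction, C3=C4 dehydrogenation and acetylation.
4. Enabling feature: C4–C5 of ring A is the α,β-bond of the C18 lactone and C5–C10 is shared with ring B. A butenolide C4=C5 dienophile tethered through C6–C9 to a C10=C1–C2=C3 diene therefore gives both rings and the quaternary C5 at once. The C12 ketone, conjugated to C1 through furan C13=C16, then allows reduction of the leftover C1=C2 bond and equilibration of C1.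
5. Stereochemistry: C9 from (R)-lactate by [3,3] chirality transfer; C7 by ligand control in the Ni/Cr coupling; C5 and C10 in the Diels–Alder step (endo lactone, chair tether); C1 by thermodynamic equilibration.

Key step: step 17

Remark: compounds 1, 8, 16 and all named reagents are taken to be commercial; α is the face of C19 and C20, β that of H10.

**Route**

Step 1
Reactants: 1 methyl (2R)-2-hydroxypropanoate
Product: 2 methyl (2R)-2-[(tert-butyldimethylsilyl)oxy]propanoate
Conditions: TBSCl, imidazole, DMF, 0 °C to rt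
Reagents that add atoms: tert-butyldimethylsilyl chloride, C[Si](C)(Cl)C(C)(C)C
Why: Standard silyl ether formation masks the carbinol that later steers the Claisen step and leaves the stereocenter untouched.

Step 2
Reactants: 2 methyl (2R)-2-[(tert-butyldimethylsilyl)oxy]propanoate
Product: 4 (3E,5R)-5-[(tert-butyldimethylsilyl)oxy]-3-methylhex-3-en-2-one, via silyloxy aldehyde 3 (not isolated)
Conditions: i-Bu2AlH, CH2Cl2, −78 °C; then 3-(triphenylphosphoranylidene)butan-2-one, PhMe, 80 °C
Reagents that add atoms: 3-(triphenylphosphoranylidene)butan-2-one, CC(=O)C(C)=P(c1ccccc1)(c1ccccc1)c1ccccc1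
Why: Half-reduction of the ester and Wittig olefination with a keto-stabilised ylide should give the (E)-trisubstituted enone, the crude α-silyloxy aldehyde being used at once so that it does not epimerise.

Step 3
Reactants: 4 (3E,5R)-5-[(tert-butyldimethylsilyl)oxy]-3-methylhex-3-en-2-one
Product: 6 (3E,5R)-5-[(tert-butyldimethylsilyl)oxy]-3-methylhexa-1,3-dien-2-yl trifluoromethanesulfonate, via potassium dienolate 5 (not isolated)
Conditions: KN(SiMe3)2, THF, −78 °C; then PhNTf2, −78 °C to 0 °C
Reagents that add atoms: N-phenylbis(trifluoromethanesulfonimide), O=S(=O)(N(c1ccccc1)S(=O)(=O)C(F)(F)F)C(F)(F)F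
Why: Kinetic deprotonation of the acetyl methyl group and O-sulfonylation of the cross-conjugated enolate (enol triflate formation) should give the 2-triflyloxy diene, whose CH2 carbon becomes C17.

Step 4
Reactants: 6 (3E,5R)-5-[(tert-butyldimethylsilyl)oxy]-3-methylhexa-1,3-dien-2-yl trifluoromethanesulfonate
Product: 7 (3E,5R)-5-hydroxy-3-methylhexa-1,3-dien-2-yl trifluoromethanesulfonate
Conditions: HF·pyridine, THF/pyridine, 0 °C to rt
Reagents that add atoms: none
Why: Fluoride cleavage of the secondary silyl ether (desilylation) frees the allylic alcohol while the enol triflate is inert to HF·pyridine.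

Step 5
Reactants: 8 2,3-dibromofuran
Product: 9 3-bromo-2-[(trimethylsilyl)ethynyl]furan
Conditions: Me3SiC≡CH, PdCl2(PPh3)2 (2 mol %), CuI (4 mol %), Et3N, THF, rt
Reagents that add atoms: ethynyltrimethylsilane, C#C[Si](C)(C)C
Why: Sonogashira coupling takes place at the more reactive C2–Br bond next to the ring oxygen, as is usual for 2,3-dihalofurans.

Step 6
Reactants: 9 3-bromo-2-[(trimethylsilyl)ethynyl]furan
Product: 11 1-{2-[(trimethylsilyl)ethynyl]furan-3-yl}ethan-1-one, via 3-lithiofuran 10 (not isolated)
Conditions: n-BuLi, THF, −78 °C; then N-methoxy-N-methylacetamide, −78 °C to 0 °C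
Reagents that add atoms: N-methoxy-N-methylacetamide, CC(=O)N(C)OC
Why: Bromine–lithium exchange and acylation with the N-methoxy-N-methyl amide, whose chelated adduct stops at the ketone, install the acetyl group; the alkynyl group at C2 blocks migration of lithium to the α position.

Step 7
Reactants: 11 1-{2-[(trimethylsilyl)ethynyl]furan-3-yl}ethan-1-one
Product: 13 3-(1,1-dimethoxyethyl)-2-ethynylfuran, via silylated ketal 12 (not isolated)
Conditions: HC(OMe)3, MeOH, TsOH (cat.), rt; then K2CO3, rt
Reagents that add atoms: trimethyl orthoformate, COC(OC)OC; methanol, CO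
Why: Acid-catalysed ketalisation with the orthoester as water scavenger is followed in the same methanol solution by carbonate-mediated protodesilylation of the alkynylsilane, the ketal being stable to base.

Step 8
Reactants: 7 (3E,5R)-5-hydroxy-3-methylhexa-1,3-dien-2-yl trifluoromethanesulfonate; 13 3-(1,1-dimethoxyethyl)-2-ethynylfuran
Product: 15 (3R,4E)-3-[2-(2-ethynylfuran-3-yl)-2-oxoethyl]-3-methylhexa-1,4-dien-2-yl trifluoromethanesulfonate, via allyl vinyl ether 14 (not isolated)
Conditions: 13 (3 equiv), EtCO2H (10 mol %), xylene, 140 °C, removal of MeOH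
Reagents that add atoms: none
Why: Ketal exchange and loss of methanol give allyl vinyl ether 14, which undergoes the Claisen rearrangement (ketal Claisen variant) through a chair with the carbinol methyl equatorial, so that the (R)-carbinol and the (E)-alkene transfer chirality to the quaternary (R)-C9 and leave an (E)-propenyl group.

Step 9
Reactants: 16 2-[(4S)-2,2-dimethyl-1,3-dioxolan-4-yl]ethan-1-ol
Product: 17 2-[(4S)-2,2-dimethyl-1,3-dioxolan-4-yl]acetaldehyde
Conditions: Dess–Martin periodinane, NaHCO3, CH2Cl2, 0 °C to rt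
Reagents that add atoms: none
Why: Dess–Martin oxidation of the primary alcohol gives the aldehyde without touching the acetonide or its stereocenter.

Step 10
Reactants: 15 (3R,4E)-3-[2-(2-ethynylfuran-3-yl)-2-oxoethyl]-3-methylhexa-1,4-dien-2-yl trifluoromethanesulfonate; 17 2-[(4S)-2,2-dimethyl-1,3-dioxolan-4-yl]acetaldehyde
Product: 18 (3R,5S)-6-[(4S)-2,2-dimethyl-1,3-dioxolan-4-yl]-1-(2-ethynylfuran-3-yl)-5-hydroxy-3-methyl-4-methylidene-3-[(1E)-prop-1-en-1-yl]hexan-1-one
Conditions: CrCl2 (4 equiv), NiCl2 (2 mol %), chiral oxazoline sulfonamide ligand (enantiomer giving the 7S carbinol), Et3N, THF, rt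
Reagents that add atoms: none
Why: Nozaki–Hiyama–Kishi coupling: nickel inserts into the alkenyl triflate, the alkenyl group is passed to chromium and adds to the aldehyde only (aryl ketone and terminal alkyne are tolerated), and the chiral sulfonamide ligand on chromium should set the (S)-carbinol at C7.

Step 11
Reactants: 18 the allylic alcohol of step 10
Product: 19 (3R,5S)-5-[(tert-butyldimethylsilyl)oxy]-6-[(4S)-2,2-dimethyl-1,3-dioxolan-4-yl]-1-(2-ethynylfuran-3-yl)-3-methyl-4-methylidene-3-[(1E)-prop-1-en-1-yl]hexan-1-one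
Conditions: TBSOTf, 2,6-lutidine, CH2Cl2, −78 °C
Reagents that add atoms: tert-butyldimethylsilyl trifluoromethanesulfonate, C[Si](C)(OS(=O)(=O)C(F)(F)F)C(C)(C)C
Why: Silylation of the hindered allylic alcohol with the silyl triflate (silyl ether formation) is fast at −78 °C, where the aryl ketone is not enolised.

Step 12
Reactants: 19 the silyl ether acetonide of step 11
Product: 20 (3R,5S,7S)-5-[(tert-butyldimethylsilyl)oxy]-1-(2-ethynylfuran-3-yl)-7,8-dihydroxy-3-methyl-4-methylidene-3-[(1E)-prop-1-en-1-yl]octan-1-one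
Conditions: AcOH/H2O/THF (3:1:1), 40 °C
Reagents that add atoms: none
Why: Mild acid hydrolysis of the acetonide (acetal cleavage) frees the 1,2-diol while the secondary silyl ether survives.

Step 13
Reactants: 20 the diol of step 12
Product: 21 primary (diethoxyphosphoryl)acetate of diol 20 (ester at O-8 of the octanone chain)
Conditions: (EtO)2P(O)CH2CO2H, EDC·HCl, DMAP (cat.), CH2Cl2, 0 °C
Reagents that add atoms: (diethoxyphosphoryl)acetic acid, OC(=O)CP(=O)(OCC)OCC
Why: Carbodiimide esterification at low temperature acylates the primary hydroxyl in preference to the secondary one.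

Step 14
Reactants: 21 the primary phosphonoacetate of step 13
Product: 22 the corresponding C5 ketone (α-acyloxy ketone bearing the 7S silyl ether and 9R centre)
Conditions: Dess–Martin periodinane, NaHCO3, CH2Cl2, rt
Reagents that add atoms: none
Why: Dess–Martin oxidation of the remaining secondary alcohol gives the α-acyloxy ketone under buffered, non-basic conditions that spare the β-silyloxy group.

Step 15
Reactants: 22 the α-acyloxy ketone of step 14
Product: 23 4-[(2S,4R,5E)-2-[(tert-butyldimethylsilyl)oxy]-4-[2-(2-ethynylfuran-3-yl)-2-oxoethyl]-4-methyl-3-methylidenehept-5-en-1-yl]furan-2(5H)-one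
Conditions: LiCl, i-Pr2NEt, MeCN, rt
Reagents that add atoms: none
Why: Intramolecular Horner–Wadsworth–Emmons olefination of the ketone by the phosphonoacetate under mild LiCl/amine conditions closes the butenolide and forms C4=C5.

Step 16
Reactants: 23 the butenolide enyne of step 15
Product: 24 (6R)-6-[(3S)-3-[(tert-butyldimethylsilyl)oxy]-4-(5-oxo-2,5-dihydrofuran-3-yl)but-1-en-2-yl]-8-ethenyl-6-methyl-5,6-dihydro-4H-cyclohepta[b]furan-4-one
Conditions: second-generation Grubbs catalyst (10 mol %), ethylene (1 atm), CH2Cl2, 40 °C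
Reagents that add atoms: ethylene, C=C
Why: Ring-closing enyne metathesis: the ruthenium carbene joins the alkyne carbon C1 to C10 of the propenyl group (seven-membered ring) and ethylene caps C2 as a vinyl group, while the hindered 1,1-disubstituted C8=C17 alkene and the electron-poor butenolide should stay out of the catalytic cycle.

Step 17
Reactants: 24 the butenolide-tethered diene of step 16
Product: 25 Diels–Alder adduct (4R,5S,7S,9R,10R; 7β-silyloxy; C1=C2 and C8=C17 alkenes; cis-fused saturated 18,19-lactone; 12-ketone)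
Conditions: PhMe (0.005 M), BHT (cat.), 150 °C, sealed tube
Reagents that add atoms: none
Why: Thermal, concerted intramolecular [4+2] cycloaddition of a 1,7,9-decatriene in which the butenolide C4=C5 (activated by C18=O) is the dienophile and C10=C1–C2=C3 the diene; the closest known reaction type is the intramolecular Diels–Alder reaction of terminally activated (E)-decatrienes and of tethered butenolides to trans-fused decalins. Ring B is closed as the six-membered tether ring by the C5–C10 bond, and ring A as the new cyclohexene by the C5–C10 and C3–C4 bonds; the lactone, ring C and the furan are carried through unchanged. C5 and C10 arise trans (C19 anti to H10) from the transition state with the lactone endo under the diene and the tether exo, and C4 is cis to C19 because the dienophile geometry is fixed in the five-membered ring. The diene face is fixed by the existing C7 and C9 centres: only the chair tether with C7–OSi and C11 equatorial (C20 axial) is free of a syn-triaxial clash, which gives 5S,10R from 7S,9R. The step needs endo over exo selectivity; it is favoured by the E relationship of C18 to the tether (secondary overlap of C18=O with the diene) and by the furan-bearing C1, which clashes with the tether in the exo-lactone arrangement, while high dilution and BHT suppress diene polymerisation.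

Step 18
Reactants: 25 the Diels–Alder adduct of step 17
Product: 27 (1R,4R,5S,7S,9R,10R)-1,2-dihydro ketone (C1–H α; saturated lactone), via C1 epimer 26 (not isolated)
Conditions: [(Ph3P)CuH]6 (0.5 equiv), t-BuOH (2 equiv), PhMe, rt; then KOt-Bu (0.3 equiv), t-BuOH/THF, 40 °C
Reagents that add atoms: none
Why: Proposed new method: C2 is the δ-carbon of a dienone in which the furan C13=C16 bond relays conjugation from the C12 ketone, so the phosphine-ligated copper hydride should add hydride to C2 and give a copper dienolate that is protonated at C1 from the open β face (26); KOt-Bu then equilibrates C1 through the same extended enolate to 27, in which C16 is equatorial instead of syn-axial to C19 and C20; the closest known reaction types are copper hydride 1,6-reduction of dienones and conjugate reduction of alkenyl heteroarenes, and the isolated C8=C17 alkene and the saturated lactone are not reduced.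

Step 19
Reactants: 27 the 1,2-dihydro ketone of step 18
Product: 29 (1R,5S,7S,9R,10R)-7-silyloxy enoate (C3=C4 conjugated 18,19-lactone), via bis-silyl ether 28 (not isolated)
Conditions: LiN(i-Pr)2 (3 equiv), Me3SiCl (4 equiv), THF, −78 °C; then Pd(OAc)2 (1.2 equiv), MeCN, rt; aqueous citric acid work-up
Reagents that add atoms: none
Why: Saegusa–Ito oxidation: the lactone-derived silyl ketene acetal transmetalates to a C4 palladium enolate whose only β-hydrogens are on C3, giving the C3=C4 bond in conjugation with C18=O, whereas the C12 silyl enol ether has no β-hydrogen (C9 is quaternary) and is hydrolysed back to the ketone on work-up.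

Step 20
Reactants: 29 the silyloxy enoate of step 19
Product: 31 target CNP0273675.1 (1R,5S,7S,9R,10R; 7β-acetate), via free alcohol 30 (not isolated)
Conditions: Bu4NF, AcOH, THF, 0 °C to rt; then Ac2O, Et3N, DMAP (cat.), rt
Reagents that add atoms: acetic anhydride, CC(=O)OC(C)=O
Why: Fluoride desilylation followed in the same flask by DMAP-catalysed acetylation converts the equatorial 7β-silyl ether into the acetate with retention at C7.

**Compound list**

1 | methyl (2R)-2-hydroxypropanoate | C[C@@H](O)C(=O)OC | starting material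
2 | methyl (2R)-2-[(tert-butyldimethylsilyl)oxy]propanoate | C[C@@H](O[Si](C)(C)C(C)(C)C)C(=O)OC | intermediate
3 | (2R)-2-[(tert-butyldimethylsilyl)oxy]propanal | C[C@@H](O[Si](C)(C)C(C)(C)C)C=O | intermediate
4 | (3E,5R)-5-[(tert-butyldimethylsilyl)oxy]-3-methylhex-3-en-2-one | C[C@@H](O[Si](C)(C)C(C)(C)C)/C=C(\C)C(C)=O | intermediate
5 | potassium (3E,5R)-5-[(tert-butyldimethylsilyl)oxy]-3-methylhexa-1,3-dien-2-olate | C[C@@H](O[Si](C)(C)C(C)(C)C)/C=C(\C)C(=C)[O-].[K+] | intermediate
6 | (3E,5R)-5-[(tert-butyldimethylsilyl)oxy]-3-methylhexa-1,3-dien-2-yl trifluoromethanesulfonate | C[C@@H](O[Si](C)(C)C(C)(C)C)/C=C(\C)C(=C)OS(=O)(=O)C(F)(F)F | intermediate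
7 | (3E,5R)-5-hydroxy-3-methylhexa-1,3-dien-2-yl trifluoromethanesulfonate | C[C@@H](O)/C=C(\C)C(=C)OS(=O)(=O)C(F)(F)F | intermediate
8 | 2,3-dibromofuran | Brc1ccoc1Br | starting material
9 | 3-bromo-2-[(trimethylsilyl)ethynyl]furan | C[Si](C)(C)C#Cc1occc1Br | intermediate
10 | 3-lithio-2-[(trimethylsilyl)ethynyl]furan | [Li]c1ccoc1C#C[Si](C)(C)C | intermediate
11 | 1-{2-[(trimethylsilyl)ethynyl]furan-3-yl}ethan-1-one | CC(=O)c1ccoc1C#C[Si](C)(C)C | intermediate
12 | 3-(1,1-dimethoxyethyl)-2-[(trimethylsilyl)ethynyl]furan | COC(C)(OC)c1ccoc1C#C[Si](C)(C)C | intermediate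
13 | 3-(1,1-dimethoxyethyl)-2-ethynylfuran | COC(C)(OC)c1ccoc1C#C | intermediate
14 | (3E,5R)-5-{[1-(2-ethynylfuran-3-yl)ethenyl]oxy}-3-methylhexa-1,3-dien-2-yl trifluoromethanesulfonate | C=C(O[C@H](C)/C=C(\C)C(=C)OS(=O)(=O)C(F)(F)F)c1ccoc1C#C | intermediate
15 | (3R,4E)-3-[2-(2-ethynylfuran-3-yl)-2-oxoethyl]-3-methylhexa-1,4-dien-2-yl trifluoromethanesulfonate | C#Cc1occc1C(=O)C[C@](C)(/C=C/C)C(=C)OS(=O)(=O)C(F)(F)F | intermediate
16 | 2-[(4S)-2,2-dimethyl-1,3-dioxolan-4-yl]ethan-1-ol | CC1(C)OC[C@H](CCO)O1 | starting material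
17 | 2-[(4S)-2,2-dimethyl-1,3-dioxolan-4-yl]acetaldehyde | CC1(C)OC[C@H](CC=O)O1 | intermediate
18 | (3R,5S)-6-[(4S)-2,2-dimethyl-1,3-dioxolan-4-yl]-1-(2-ethynylfuran-3-yl)-5-hydroxy-3-methyl-4-methylidene-3-[(1E)-prop-1-en-1-yl]hexan-1-one | C#Cc1occc1C(=O)C[C@](C)(/C=C/C)C(=C)[C@@H](O)C[C@H]1COC(C)(C)O1 | intermediate
19 | (3R,5S)-5-[(tert-butyldimethylsilyl)oxy]-6-[(4S)-2,2-dimethyl-1,3-dioxolan-4-yl]-1-(2-ethynylfuran-3-yl)-3-methyl-4-methylidene-3-[(1E)-prop-1-en-1-yl]hexan-1-one | C#Cc1occc1C(=O)C[C@](C)(/C=C/C)C(=C)[C@@H](O[Si](C)(C)C(C)(C)C)C[C@H]1COC(C)(C)O1 | intermediate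
20 | (3R,5S,7S)-5-[(tert-butyldimethylsilyl)oxy]-1-(2-ethynylfuran-3-yl)-7,8-dihydroxy-3-methyl-4-methylidene-3-[(1E)-prop-1-en-1-yl]octan-1-one | C#Cc1occc1C(=O)C[C@](C)(/C=C/C)C(=C)[C@@H](O[Si](C)(C)C(C)(C)C)C[C@H](O)CO | intermediate
21 | primary (diethoxyphosphoryl)acetate of diol 20 | C#Cc1occc1C(=O)C[C@](C)(/C=C/C)C(=C)[C@@H](O[Si](C)(C)C(C)(C)C)C[C@H](O)COC(=O)CP(=O)(OCC)OCC | intermediate
22 | C5 ketone of 21 (α-acyloxy ketone) | C#Cc1occc1C(=O)C[C@](C)(/C=C/C)C(=C)[C@@H](O[Si](C)(C)C(C)(C)C)CC(=O)COC(=O)CP(=O)(OCC)OCC | intermediate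
23 | 4-[(2S,4R,5E)-2-[(tert-butyldimethylsilyl)oxy]-4-[2-(2-ethynylfuran-3-yl)-2-oxoethyl]-4-methyl-3-methylidenehept-5-en-1-yl]furan-2(5H)-one | C#Cc1occc1C(=O)C[C@](C)(/C=C/C)C(=C)[C@@H](O[Si](C)(C)C(C)(C)C)CC1=CC(=O)OC1 | intermediate
24 | (6R)-6-[(3S)-3-[(tert-butyldimethylsilyl)oxy]-4-(5-oxo-2,5-dihydrofuran-3-yl)but-1-en-2-yl]-8-ethenyl-6-methyl-5,6-dihydro-4H-cyclohepta[b]furan-4-one | C=CC1=C[C@](C)(C(=C)[C@@H](O[Si](C)(C)C(C)(C)C)CC2=CC(=O)OC2)CC(=O)c2ccoc21 | intermediate
25 | Diels–Alder adduct (4R,5S,7S,9R,10R; 7β-silyloxy; C1=C2; C8=C17; cis-fused saturated 18,19-lactone; 12-ketone) | C=C1[C@@H](O[Si](C)(C)C(C)(C)C)C[C@@]23COC(=O)[C@@H]2CC=C2c4occc4C(=O)C[C@]1(C)[C@@H]23 | intermediate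
26 | (1S) epimer of 27 (C1–H β) | C=C1[C@@H](O[Si](C)(C)C(C)(C)C)C[C@@]23COC(=O)[C@@H]2CC[C@@H]2c4occc4C(=O)C[C@]1(C)[C@@H]23 | intermediate
27 | (1R,4R,5S,7S,9R,10R)-1,2-dihydro ketone (C1–H α; saturated lactone) | C=C1[C@@H](O[Si](C)(C)C(C)(C)C)C[C@@]23COC(=O)[C@@H]2CC[C@H]2c4occc4C(=O)C[C@]1(C)[C@@H]23 | intermediate
28 | bis(trimethylsilyl) derivative of 27 (lactone ketene acetal and C12 enol ether) | C=C1[C@@H](O[Si](C)(C)C(C)(C)C)C[C@@]23COC(O[Si](C)(C)C)=C2CC[C@H]2c4occc4C(O[Si](C)(C)C)=C[C@]1(C)[C@@H]23 | intermediate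
29 | (1R,5S,7S,9R,10R)-7-[(tert-butyldimethylsilyl)oxy] enoate (C3=C4 conjugated lactone) | C=C1[C@@H](O[Si](C)(C)C(C)(C)C)C[C@@]23COC(=O)C2=CC[C@H]2c4occc4C(=O)C[C@]1(C)[C@@H]23 | intermediate
30 | (1R,5S,7S,9R,10R)-7-hydroxy enoate | C=C1[C@@H](O)C[C@@]23COC(=O)C2=CC[C@H]2c4occc4C(=O)C[C@]1(C)[C@@H]23 | intermediate
31 | target CNP0273675.1, (1R,5S,7S,9R,10R)-7-acetate | C=C1[C@@H](OC(C)=O)C[C@@]23COC(=O)C2=CC[C@H]2c4occc4C(=O)C[C@]1(C)[C@@H]23 | target

**Totals and risks**

Total step count: 20. Longest linear sequence: 16 steps (steps 1–4, 8 and 10–20).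

Steps most likely to fail:

Step 18 (Proposed new method). The hydride may not be delivered to C2 because the aromatic furan bond relays the conjugation poorly, or equilibration at C1 may stall. The fallback uses known chemistry and sets out from 25: hydrogen-atom-transfer hydrogenation with a weak metal hydride donor ([CpCr(CO)3]2 (cat.), H2 (3 atm), C6H6, 50 °C). Such a donor passes a hydrogen atom only to alkenes that give stabilised radicals, here to C2 with formation of the furan-stabilised C1 radical, and should leave the C8=C17 alkene alone. The resulting mixture of 26 and 27 is equilibrated with KOt-Bu as in the main step and the route is rejoined at 27; no new compound is made (F0).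

Step 17. The exo approach (cis-fused rings A and B) may compete, or the cycloaddition may be slow because diene and dienophile are both electron-poor, so that the diene polymerises. The fallback sets out from 24: selective 1,2-reduction of the C12 ketone (NaBH4, CeCl3·7H2O, MeOH, −40 °C) gives the C12 furylic alcohol of the triene F1, whose diene is no longer conjugated to a carbonyl group and is electron-rich. F1 should add to the Me2AlCl-activated butenolide at low temperature with a stronger endo preference to give the C12 alcohol of the cycloadduct F2. Oxidation of F2 with MnO2 returns to the route at 25.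

Step 19. Enolisation and silylation at three acidic sites may be incomplete or unselective, and the hindered C4 palladium enolate may fail to undergo β-hydride elimination. The fallback sets out from 27: soft enolisation of the ketone only (Me3SiOTf, Et3N, CH2Cl2, 0 °C) gives the C12 trimethylsilyl enol ether F3. Lactone enolate formation (LiN(i-Pr)2, THF, −78 °C) and trapping with PhSeBr (1 equiv), followed by mild acid work-up, give the 4-phenylselanyl lactone F4. Oxidation (H2O2, pyridine, CH2Cl2, 0 °C) and selenoxide syn-elimination towards C3 return to the route at 29.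

**Further compounds**

F0 | step 18 | none | none
F1 | step 17 | C12 furylic alcohol of the triene (epimers at C12) | C=CC1=C[C@](C)(C(=C)[C@@H](O[Si](C)(C)C(C)(C)C)CC2=CC(=O)OC2)CC(O)c2ccoc21
F2 | step 17 | C12 alcohol of the cycloadduct (epimers at C12) | C=C1[C@@H](O[Si](C)(C)C(C)(C)C)C[C@@]23COC(=O)[C@@H]2CC=C2c4occc4C(O)C[C@]1(C)[C@@H]23
F3 | step 19 | C12 trimethylsilyl enol ether | C=C1[C@@H](O[Si](C)(C)C(C)(C)C)C[C@@]23COC(=O)[C@@H]2CC[C@H]2c4occc4C(O[Si](C)(C)C)=C[C@]1(C)[C@@H]23
F4 | step 19 | 4-phenylselanyl lactone | C=C1[C@@H](O[Si](C)(C)C(C)(C)C)C[C@@]23COC(=O)[C@]2([Se]c5ccccc5)CC[C@H]2c4occc4C(=O)C[C@]1(C)[C@@H]23
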